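Ring A of this C20 gibberellin carries C19 (on C4) and C20 (on C10) as cis-1,3-diaxial carboxyl carbons on its α face. The route joins them as a temporary C19–O–C20 δ-lactone. A BCD tricycle holds a ring B enoate (C5=C6–C7), a C20 propionate on C10 α and a C1–C3 amide chain on C10 β. In one base-mediated cascade the propionate α-carbon (C4) adds to C5 from the α face, then, as the lactone enolate, is acylated by C3. C4 thus stitches C5 to C3, closing ring A last and fixing C5, C4 and the trans A/B fusion; the lactone is later opened and C20 oxidised.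

Key step: step 11

Remarks. Gibberellane numbering is used throughout: ring A = C1–C5, C10; ring B = C5, C6, C8–C10; ring C = C8, C9, C11–C14; ring D = C8, C13–C16; C17 = methylene, C18 = methyl, C7, C19, C20 = carboxyl carbons. α and β are used as is customary for gibberellins: β is the face of H5, H9 and C15; α is the face of C19, C20 and H6 (3β-hydroxy corresponds to ent-3α in ent-gibberellane nomenclature). Assumptions: reagent 5 is taken as purchasable (otherwise one step from tert-butyl acetate, LiN(i-Pr)2 and t-BuMe2SiCl). The bridgehead tertiary C13 hydroxyl is carried free until step 13, with one extra equivalent of base where needed.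

Step 1
Reactants: 1 methyl 4-oxobutanoate + 2 but-3-en-2-one
Product: 4 methyl 2-[(1S)-4-oxocyclohex-2-en-1-yl]acetate, via keto aldehyde 3 (not isolated)
Conditions: (S)-α,α-diphenylprolinol trimethylsilyl ether (5 mol%), ethyl 3,4-dihydroxybenzoate (20 mol%), neat, 4 °C; then dibenzylammonium trifluoroacetate (20 mol%), toluene, 40 °C
Reagents that add atoms: none
Why: Enamine-catalysed Michael addition, in which the bulky diarylmethyl silyl ether group shields one face of the E-enamine and so sets C9 as S, followed by amine-salt-catalysed intramolecular aldol condensation of the methyl ketone onto the aldehyde (Robinson-type annulation), which closes ring C without disturbing C9.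

Step 2
Reactants: 4 methyl 2-[(1S)-4-oxocyclohex-2-en-1-yl]acetate + 5 tert-butyl[(1-tert-butoxyethenyl)oxy]dimethylsilane
Product: 6 tert-butyl 2-[(1S,6S)-3-(tert-butyldimethylsilyloxy)-6-(2-methoxy-2-oxoethyl)cyclohex-2-en-1-yl]acetate
Conditions: t-BuMe2SiOTf (5 mol%), CH2Cl2, −78 °C
Reagents that add atoms: none
Why: Mukaiyama–Michael addition with silyl transfer: the ketene silyl acetal adds to C8 of the enone anti to the C9 side chain and the silyl group ends on the enolate oxygen, which fixes the C13=C14 enol ether needed for step 3.

Step 3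
Reactants: 6 tert-butyl 2-[(1S,6S)-3-(tert-butyldimethylsilyloxy)-6-(2-methoxy-2-oxoethyl)cyclohex-2-en-1-yl]acetate
Product: 7 tert-butyl 2-[(6S)-6-(2-methoxy-2-oxoethyl)-3-oxocyclohex-1-en-1-yl]acetate
Conditions: Pd(OAc)2 (1.05 equiv), MeCN, 25 °C
Reagents that add atoms: none
Why: Saegusa–Ito oxidation: divalent palladium forms the oxo-π-allyl species at C14 and β-hydride elimination of H8 gives back the enone, now carrying the acetate arm on C8, while the metal is reduced to zerovalent palladium and C9 is untouched.

Step 4
Reactants: 7 tert-butyl 2-[(6S)-6-(2-methoxy-2-oxoethyl)-3-oxocyclohex-1-en-1-yl]acetate + 8 tributyl(propa-1,2-dien-1-yl)stannane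
Product: 9 tert-butyl 2-[(1R,2S)-2-(2-methoxy-2-oxoethyl)-5-oxo-1-(prop-2-yn-1-yl)cyclohexyl]acetate
Conditions: TiCl4 (1.1 equiv), CH2Cl2, −78 °C
Reagents that add atoms: none
Why: Lewis-acid-mediated conjugate propargylation (a Sakurai-type addition in which the allenylstannane reacts at its γ-carbon with allenyl-to-propargyl transposition): the nucleophile attacks C8 anti to the pseudoaxial C9 arm, which creates the quaternary centre with C15 cis to H9 and the two ester arms cis on ring C.

Step 5
Reactants: 9 tert-butyl 2-[(1R,2S)-2-(2-methoxy-2-oxoethyl)-5-oxo-1-(prop-2-yn-1-yl)cyclohexyl]acetate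
Product: 10 CD bicyclic hydroxy diester (bicyclo[3.2.1]octane with bridgehead OH and exocyclic methylene)
Conditions: SmI2 (2.5 equiv), HMPA, t-BuOH, THF, 0 °C
Reagents that add atoms: none
Why: Ketyl–alkyne reductive cyclisation: the ketyl formed at C13 by divalent samarium adds 5-exo-dig to the axial propargyl group and the vinyl radical is reduced and protonated, which closes ring D with the bridgehead tertiary alcohol and the exocyclic methylene in one step, the configuration at C13 being dictated by the bridge.

Step 6
Reactants: 10 CD bicyclic hydroxy diester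
Product: 11 BCD β-keto ester (C5 ketone; tert-butyl ester C7 on C6)
Conditions: KOt-Bu (2.5 equiv), THF, 0 → 25 °C
Reagents that add atoms: none
Why: Dieckmann condensation closing ring B: only the enolate of the tert-butyl ester arm (C6) can condense, because a tert-butyl ester is not an acyl donor, the cis arms enforce the cis B/C fusion, and formation of the β-keto ester enolate drives the equilibrium.

Step 7
Reactants: 11 BCD β-keto ester + 12 ethyl formate
Product: 13 C10 hydroxymethylene β-keto ester (enol form of the C10 formyl ketone)
Conditions: LiN(i-Pr)2 (3.3 equiv), THF, −78 → −20 °C; then 12 (1.2 equiv), −78 → 0 °C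
Reagents that add atoms: none
Why: Claisen formylation of the β-keto ester dianion, which reacts at its more basic γ-carbon C10 and so introduces C20 as a hydroxymethylene group.

Step 8
Reactants: 13 C10 hydroxymethylene β-keto ester + 14 N-methoxy-N-methylprop-2-enamide
Product: 15 C10-quaternary formyl ketone (10α-formyl; 10β-amide chain)
Conditions: 14 (1.1 equiv), DBU (0.2 equiv), MeCN, 0 → 40 °C
Reagents that add atoms: none
Why: Base-catalysed Michael addition of the 2-formyl ketone enolate (the most acidic donor; C6 is flanked by quaternary C8 and is less acidic) in which the acceptor reaches C10 anti to the vicinal C9–C11 bond, on the β face where the neighbouring C9 carries only H9, so that the chain is β and C20 is α at the new quaternary centre.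

Step 9
Reactants: 15 C10-quaternary formyl ketone
Product: 16 C5,C20-diol (10α-hydroxymethyl; 5-hydroxy)
Conditions: NaBH4, THF/MeOH, −40 → 0 °C
Reagents that add atoms: none
Why: Borohydride reduction of the aldehyde and of the ring ketone, to which the amide and the tert-butyl ester are inert; the carbinol centre at C5 and the centre at C6 become trigonal in step 10, so their configuration is of no consequence.

Step 10
Reactants: 16 C5,C20-diol + 17 propanoyl chloride
Product: 20 ring B enoate with C20 propionate (C5=C6–C7 tert-butyl ester), via monopropionate 18 (not isolated), via mesylate 19 (not isolated)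
Conditions: 17 (1.1 equiv), pyridine, CH2Cl2, −20 °C; then MsCl (1.2 equiv), Et3N, 0 °C; then DBU, 25 °C
Reagents that add atoms: none
Why: Chemoselective acylation of the primary C20 hydroxyl, mesylation of the hindered C5 hydroxyl through sulfene and base-induced β-elimination through the C6 ester enolate (C10 is quaternary, so only one alkene can form) give the ring B enoate that carries the propionate tether; the bridgehead tertiary hydroxyl does not react.

Step 11
Reactants: 20 ring B enoate with C20 propionate
Product: 22 3-oxo 19,20-lactone (ring A closed; C7 tert-butyl ester), via Michael adduct lactone 21 (not isolated)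
Conditions: LiN(SiMe3)2 (3.5 equiv), THF, −78 → 0 °C
Reagents that add atoms: none
Why: LiN(SiMe3)2 deprotonates the propionate (more acidic than the α-CH2 of the N-methoxy-N-methylamide); the ester enolate adds to C5 of the ring B enoate in a 6-(enolendo)-exo-trig Michael closure that forms the temporary δ-lactone, the excess base or proton exchange through HN(SiMe3)2 then generates the enolate at the more acidic lactone position C4, and this enolate attacks the amide carbonyl C3 in a 6-(enolexo)-exo-trig closure of ring A, the chelated tetrahedral adduct releasing the C3 ketone only on work-up. The closest known reaction type is the tandem Michael–Dieckmann (Michael–Claisen) annulation, run here intramolecularly with an N-methoxy-N-methylamide as acyl donor. C5 is controlled by the tether: C20 sits on the α face of C10, so the six-membered lactone can only form cis-fused, C4 arrives on the α face of C5 and H5 stays β, which gives the trans A/B fusion. C4 is controlled by the bicyclo[3.3.1] frame: the C1–C3 chain is on the β face of C10, so only that face of the lactone enolate can be reached, which places C19 α (in the lactone) and the methyl C18 β. The step needs enolisation of the ester ahead of the amide, conjugate addition ahead of any Claisen reaction (the propionate enolate could reach the amide only through an eight-membered ring) and acylation at C4 instead of C6, which the higher acidity of the lactone and the crowded position of C6 next to quaternary C8 should secure. C6 is protonated reversibly and should settle trans to C4 (H6 α), the more stable arrangement, which the alkaline step 14 can complete.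

Step 12
Reactants: 22 3-oxo 19,20-lactone
Product: 23 3β-hydroxy 19,20-lactone
Conditions: KB(s-Bu)3H (2.2 equiv), THF, −78 °C
Reagents that add atoms: none
Why: Ketone reduction by a bulky trialkylborohydride, which avoids the axial path past H1β and H5β and delivers hydride along the equatorial path on the α side, as is usual for 3-ketones flanked by a quaternary C4, giving the axial 3β-alcohol; lactone and tert-butyl ester are not reduced at this temperature.

Step 13
Reactants: 23 3β-hydroxy 19,20-lactone
Product: 24 3,13-bis(triethylsilyl) ether lactone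
Conditions: Et3SiOTf (3 equiv), 2,6-lutidine, CH2Cl2, −40 → 0 °C
Reagents that add atoms: triethylsilyl trifluoromethanesulfonate, CC[Si](CC)(CC)OS(=O)(=O)C(F)(F)F
Why: Silylation of the axial secondary and the bridgehead tertiary hydroxyl with the silyl triflate; the 3-silyl ether keeps the β-hydroxy lactone from retro-aldol cleavage and from oxidation in step 14.

Step 14
Reactants: 24 3,13-bis(triethylsilyl) ether lactone
Product: 26 19,20-diacid 7-tert-butyl ester bis(silyl) ether, via hydroxy acid 25 (not isolated)
Conditions: KOH (2 M aq.), THF/MeOH, 50 °C; then AcOH to pH 8; then TEMPO (0.2 equiv), PhI(OAc)2 (2.5 equiv), MeCN/aq. NaHCO3, 0 → 25 °C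
Reagents that add atoms: potassium hydroxide, [K+].[OH-]; water, O
Why: Saponification opens the hindered δ-lactone to the C19 carboxylate and the C20 alcohol (the tert-butyl ester resists, and C6 can settle in its more stable configuration with H6 α), and the oxoammonium ion from TEMPO then oxidises the primary alcohol through the aldehyde or its lactol to the acid in the same flask, so that the hydroxy acid is never acidified and cannot re-close.

Step 15
Reactants: 26 19,20-diacid 7-tert-butyl ester bis(silyl) ether
Product: 28 target gibberellin 3β,13-dihydroxygibberell-16-ene-7,19,20-trioic acid, via tris(trimethylsilyl) ester 27 (not isolated)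
Conditions: Me3SiOTf (6 equiv), 2,6-lutidine, CH2Cl2, 0 °C; then HF·pyridine, THF, 0 → 25 °C
Reagents that add atoms: none
Why: Me3SiOTf with 2,6-lutidine cleaves the tert-butyl ester as 2-methylpropene without free strong acid, which spares the acid-sensitive 13-oxygenated 16-ene unit, and buffered HF then removes the silyl esters and both triethylsilyl ethers to give the triacid.

Compound list

1 | methyl 4-oxobutanoate | COC(=O)CCC=O | starting material
2 | but-3-en-2-one (methyl vinyl ketone) | CC(=O)C=C | starting material
3 | keto aldehyde: methyl (3S)-3-formyl-6-oxoheptanoate | COC(=O)C[C@@H](C=O)CCC(C)=O | intermediate (not isolated)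
4 | methyl 2-[(1S)-4-oxocyclohex-2-en-1-yl]acetate | COC(=O)C[C@H]1C=CC(=O)CC1 | intermediate
5 | tert-butyl[(1-tert-butoxyethenyl)oxy]dimethylsilane (ketene silyl acetal of tert-butyl acetate) | C=C(OC(C)(C)C)O[Si](C)(C)C(C)(C)C | starting material
6 | tert-butyl 2-[(1S,6S)-3-(tert-butyldimethylsilyloxy)-6-(2-methoxy-2-oxoethyl)cyclohex-2-en-1-yl]acetate (side chains trans) | COC(=O)C[C@@H]1CCC(O[Si](C)(C)C(C)(C)C)=C[C@H]1CC(=O)OC(C)(C)C | intermediate
7 | tert-butyl 2-[(6S)-6-(2-methoxy-2-oxoethyl)-3-oxocyclohex-1-en-1-yl]acetate | COC(=O)C[C@@H]1CCC(=O)C=C1CC(=O)OC(C)(C)C | intermediate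
8 | tributyl(propa-1,2-dien-1-yl)stannane | C=C=C[Sn](CCCC)(CCCC)CCCC | starting material
9 | tert-butyl 2-[(1R,2S)-2-(2-methoxy-2-oxoethyl)-5-oxo-1-(prop-2-yn-1-yl)cyclohexyl]acetate (ester arms cis, propargyl trans to the C9 arm) | C#CC[C@]1(CC(=O)OC(C)(C)C)CC(=O)CC[C@H]1CC(=O)OC | intermediate
10 | CD bicyclic hydroxy diester: tert-butyl 2-[5-hydroxy-2-(2-methoxy-2-oxoethyl)-6-methylidenebicyclo[3.2.1]octan-1-yl]acetate, C8, C9 and C13 configured as in the target, ester arms cis | C=C1C[C@]2(CC(=O)OC(C)(C)C)C[C@@]1(O)CC[C@H]2CC(=O)OC | intermediate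
11 | BCD β-keto ester: C5 ketone, tert-butyl ester (C7) on C6, 13-OH, 16-methylene, rings B/C cis-fused with H9 and C15 β; C6 epimerisable | C=C1C[C@]23C[C@@]1(O)CC[C@H]2CC(=O)C3C(=O)OC(C)(C)C | intermediate
12 | ethyl formate | CCOC=O | starting material
13 | C10 hydroxymethylene β-keto ester (enol form of the 10-formyl-5-ketone; C20 in place; C6 epimerisable) | C=C1C[C@]23C[C@@]1(O)CC[C@H]2C(=CO)C(=O)C3C(=O)OC(C)(C)C | intermediate
14 | N-methoxy-N-methylprop-2-enamide | C=CC(=O)N(C)OC | starting material
15 | C10-quaternary formyl ketone: 10α-formyl (C20), 10β-[3-(methoxy(methyl)amino)-3-oxopropyl] (C1–C3), C5 ketone, C6 tert-butyl ester; C6 epimerisable | C=C1C[C@]23C[C@@]1(O)CC[C@H]2[C@](C=O)(CCC(=O)N(C)OC)C(=O)C3C(=O)OC(C)(C)C | intermediate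
16 | C5,C20-diol: 10α-hydroxymethyl, 5-hydroxy, 10β-amide chain, C6 tert-butyl ester; mixture at C5 and C6 | C=C1C[C@]23C[C@@]1(O)CC[C@H]2[C@](CO)(CCC(=O)N(C)OC)C(O)C3C(=O)OC(C)(C)C | intermediate
17 | propanoyl chloride | CCC(=O)Cl | starting material
18 | monopropionate: 20-O-propanoyl derivative of 16 | C=C1C[C@]23C[C@@]1(O)CC[C@H]2[C@](COC(=O)CC)(CCC(=O)N(C)OC)C(O)C3C(=O)OC(C)(C)C | intermediate (not isolated)
19 | mesylate: 5-O-methanesulfonyl derivative of 18 | C=C1C[C@]23C[C@@]1(O)CC[C@H]2[C@](COC(=O)CC)(CCC(=O)N(C)OC)C(OS(C)(=O)=O)C3C(=O)OC(C)(C)C | intermediate (not isolated)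
20 | ring B enoate with C20 propionate: C5=C6 double bond conjugated with the C7 tert-butyl ester, 10α-(propanoyloxymethyl), 10β-amide chain, 13-OH, 16-methylene | C=C1C[C@]23C[C@@]1(O)CC[C@H]2[C@](COC(=O)CC)(CCC(=O)N(C)OC)C=C3C(=O)OC(C)(C)C | intermediate
21 | Michael adduct lactone: 19,20-δ-lactone with the C4–C5 bond on the α face of C5 (H5 β), amide chain still open; C4 and C6 not fixed | C=C1C[C@]23C[C@@]1(O)CC[C@H]2[C@@]4(CCC(=O)N(C)OC)COC(=O)C(C)[C@H]4C3C(=O)OC(C)(C)C | intermediate (not isolated)
22 | 3-oxo 19,20-lactone: tetracyclic gibberellane skeleton, C3 ketone, 4β-methyl, C19 (α) lactonised to the 10α-CH2O (C20), H5 β, H6 α, C7 tert-butyl ester β, 13-OH, 16-methylene | C=C1C[C@]23C[C@@]1(O)CC[C@H]2[C@]15CCC(=O)[C@@](C)(C(=O)OC5)[C@H]1[C@@H]3C(=O)OC(C)(C)C | intermediate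
23 | 3β-hydroxy 19,20-lactone (axial 3β-OH; otherwise as 22) | C=C1C[C@]23C[C@@]1(O)CC[C@H]2[C@]15CC[C@H](O)[C@@](C)(C(=O)OC5)[C@H]1[C@@H]3C(=O)OC(C)(C)C | intermediate
24 | 3,13-bis(triethylsilyl) ether lactone | C=C1C[C@]23C[C@@]1(O[Si](CC)(CC)CC)CC[C@H]2[C@]15CC[C@H](O[Si](CC)(CC)CC)[C@@](C)(C(=O)OC5)[C@H]1[C@@H]3C(=O)OC(C)(C)C | intermediate
25 | hydroxy acid: C19 carboxylic acid, 10α-hydroxymethyl (C20), C7 tert-butyl ester, 3,13-bis(triethylsilyl) ether (formed as its potassium salt) | C=C1C[C@]23C[C@@]1(O[Si](CC)(CC)CC)CC[C@H]2[C@]1(CO)CC[C@H](O[Si](CC)(CC)CC)[C@@](C)(C(=O)O)[C@H]1[C@@H]3C(=O)OC(C)(C)C | intermediate (not isolated)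
26 | 19,20-diacid 7-tert-butyl ester bis(silyl) ether | C=C1C[C@]23C[C@@]1(O[Si](CC)(CC)CC)CC[C@H]2[C@]1(C(=O)O)CC[C@H](O[Si](CC)(CC)CC)[C@@](C)(C(=O)O)[C@H]1[C@@H]3C(=O)OC(C)(C)C | intermediate
27 | tris(trimethylsilyl) ester of the 3,13-bis(triethylsilyl) ether triacid | C=C1C[C@]23C[C@@]1(O[Si](CC)(CC)CC)CC[C@H]2[C@]1(C(=O)O[Si](C)(C)C)CC[C@H](O[Si](CC)(CC)CC)[C@@](C)(C(=O)O[Si](C)(C)C)[C@H]1[C@@H]3C(=O)O[Si](C)(C)C | intermediate (not isolated)
28 | target gibberellin: 3β,13-dihydroxygibberell-16-ene-7,19,20-trioic acid (ent-3α,13-dihydroxygibberell-16-ene-7,19,20-trioic acid) | C=C1C[C@]23C[C@@]1(O)CC[C@H]2[C@]1(C(=O)O)CC[C@H](O)[C@@](C)(C(=O)O)[C@H]1[C@@H]3C(=O)O | target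

Total step count: 15. Longest linear sequence: 15 steps (the route is linear from 1; compounds 2, 5, 8, 12, 14 and 17 are bought).

Steps most likely to fail

Step 11. The cascade may stall after the conjugate addition because proton transfer to the lactone position is slow, or the amide may be acylated by the wrong (C6) enolate. The fallback sets out from 20 and closes ring A by an aldol reaction instead of an acylation. LiN(SiMe3)2 (2.1 equiv) at −78 °C with an early quench would give the Michael adduct lactone 21, now isolated. Reduction of its N-methoxy-N-methylamide with Cp2Zr(H)Cl (THF, 25 °C, short reaction time, so that the 1,1-disubstituted alkene is not hydrozirconated) would give the aldehyde lactone F1. An intramolecular aldol reaction of the lactone enolate (KOt-Bu, 0.2 equiv, t-BuOH/THF, −20 °C), the reverse of the retro-aldol opening of ring A that 3-hydroxy gibberellins undergo in base, should close ring A under the same bicyclic control of C4 and give the 3-hydroxy lactone F2, in which the configuration at C3 need not be controlled and C6 can settle under the alkoxide. Oxidation with Dess–Martin periodinane (NaHCO3, CH2Cl2, 0 °C) would give the 3-ketone, and the route is rejoined at 22.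

Step 14. The hydroxy acid may re-close to the lactone before or during the oxidation, and the triethylsilyl ethers may be partly lost in hot alkali, which would reopen the way to retro-aldol epimerisation at C3. The fallback sets out from 24 and avoids the hydroxy acid. LiBH4 (THF/MeOH, 50 °C) would reduce the lactone to the 19,20-diol F3, with the tert-butyl ester and the silyl ethers intact. A Swern oxidation would give the 19,20-dialdehyde F4. A Pinnick oxidation (NaClO2, NaH2PO4, 2-methylbut-2-ene, t-BuOH/H2O) would then give the diacid, and the route is rejoined at 26.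

Step 8. Addition of the stabilised enolate to the weakly electrophilic acrylamide may be slow, and the formyl group may be lost by retro-Claisen cleavage during long exposure to base. The fallback sets out from 13 and uses a more electrophilic acceptor, the amide being made afterwards. Michael addition to S-ethyl prop-2-enethioate (Et3N, 0.2 equiv, CH2Cl2, 0 °C) should give the thioester adduct F5 quickly and with the same facial preference at C10. Aminolysis of the thioester with N,O-dimethylhydroxylamine hydrochloride and i-Pr2NEt, promoted by silver trifluoroacetate (THF, 25 °C), conditions that should leave the aldehyde, the ketone and the tert-butyl ester alone, would then give the amide. The route is rejoined at 15.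

Further compounds
F1 | step 11 | aldehyde lactone: 19,20-δ-lactone with 10β-(3-oxopropyl) chain, C7 tert-butyl ester, 13-OH, 16-methylene; C4 and C6 not fixed | C=C1C[C@]23C[C@@]1(O)CC[C@H]2[C@@]4(CCC=O)COC(=O)C(C)[C@H]4C3C(=O)OC(C)(C)C
F2 | step 11 | 3-hydroxy lactone: 3-hydroxy 19,20-lactone as 23 but as a mixture of epimers at C3 | C=C1C[C@]23C[C@@]1(O)CC[C@H]2[C@]15CCC(O)[C@@](C)(C(=O)OC5)[C@H]1[C@@H]3C(=O)OC(C)(C)C
F3 | step 14 | 19,20-diol: 4α- and 10α-hydroxymethyl, 3,13-bis(triethylsilyl) ether, C7 tert-butyl ester | C=C1C[C@]23C[C@@]1(O[Si](CC)(CC)CC)CC[C@H]2[C@]1(CO)CC[C@H](O[Si](CC)(CC)CC)[C@@](C)(CO)[C@H]1[C@@H]3C(=O)OC(C)(C)C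
F4 | step 14 | 19,20-dialdehyde: 4α- and 10α-formyl, 3,13-bis(triethylsilyl) ether, C7 tert-butyl ester | C=C1C[C@]23C[C@@]1(O[Si](CC)(CC)CC)CC[C@H]2[C@]1(C=O)CC[C@H](O[Si](CC)(CC)CC)[C@@](C)(C=O)[C@H]1[C@@H]3C(=O)OC(C)(C)C
F5 | step 8 | thioester adduct: 10α-formyl, 10β-[3-(ethylsulfanyl)-3-oxopropyl], C5 ketone, C6 tert-butyl ester; C6 epimerisable | C=C1C[C@]23C[C@@]1(O)CC[C@H]2[C@](C=O)(CCC(=O)SCC)C(=O)C3C(=O)OC(C)(C)C
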